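**Plan**

- Benzofuran numbering is used: O1, C2 (CH bearing the carbinol), C3 (CH2), C3a (quaternary), C4 (C=O), C5 (acyl), C6 (enol), C7 (prenyl), C7a.
- Cuts: first the tertiary C–OH bond (the side chain is a hydrated isopropenyl group), then O1–C2 and C3–C3a together, last the two ring–prenyl bonds. This leaves phlorisobutyrophenone, prenyl bromide and isoprene monoxide.
- Enabling feature: the dihydrofuran ring (O1–C2–C3–C3a–C7a) is a C3–C2 bridge between the nucleophilic ring carbon C3a and the enol oxygen O1 of a mirror-symmetric 3,5-diprenyl acylphloroglucinol. C3, C2 and the three side-chain carbons are therefore one isoprene unit that is electrophilic at both ends.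
- Forward: double C-prenylation builds the arene; one Pd(0)/chiral-ligand flask dearomatises it (C3–C3a) and closes the only new ring (O1–C2); a chemoselective Markovnikov hydration ends the route.
- Stereochemistry: C3a comes from the ligand-controlled choice between the two enantiotopic faces at either prenylated carbon in the C–C step, and C2 from ligand-controlled face selection of an equilibrating π-allyl in the C–O step. The last step touches neither centre.

Key step: step 2

Assumption: the ligand enantiomer that leads to the (3aS) series cannot be predicted with confidence for this substrate class; the ligand is defined as the one that gives this series, and the first experiment would show which that is. Compounds 1, 2 and 4 are taken as catalogue chemicals.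

**Step 1**
Reactants: 1 phlorisobutyrophenone (2,4,6-trihydroxyisobutyrophenone); 2 prenyl bromide (1-bromo-3-methylbut-2-ene)
Product: 3 deoxycohumulone [1-(2,4,6-trihydroxy-3,5-diprenylphenyl)-2-methylpropan-1-one]
Conditions: 2 (2.1 equiv), 10% aq KOH, 0 °C
Reagents that add atoms: none
Why: In water the hydrogen-bonded phloroglucinolate reacts with the soft allylic bromide at carbon and not at oxygen, so the two free ring CH positions are alkylated in turn (double C-prenylation of an acylphloroglucinol, the standard entry to deoxyhumulones); no stereocentre is formed.

**Step 2**
Reactants: 3 deoxycohumulone; 4 isoprene monoxide (racemic 2-methyl-2-vinyloxirane)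
Product: 6 (2S,3aS)-6-hydroxy-5-isobutyryl-2-(prop-1-en-2-yl)-3a,7-diprenyl-2,3-dihydro-1-benzofuran-4(3aH)-one (isopropenyl trans to the C3a prenyl group), via hydroxyprenyl dienone 5 (not isolated)
Conditions: Pd2(dba)3·CHCl3 (2.5 mol%), DACH-phenyl Trost ligand (7.5 mol%, enantiomer chosen for the (2S,3aS) product), 4 (1.1 equiv, slow addition), degassed CH2Cl2, 0 °C → rt, then 40 °C
Reagents that add atoms: none
Why: Proposed new method: Pd(0) ionises racemic 4 to a zwitterionic π-allyl (the epoxide stereocentre ends as an sp2 carbon, so the racemate suffices) whose alkoxide deprotonates 3, the phenolate then bonds through a prenyl-bearing ring carbon to the CH2 terminus (C3a–C3, loss of aromaticity, dienone 5), and the primary allylic alcohol of 5, activated by hydrogen bonding to the strongly acidic enol of the same molecule, ionises a second time so that the enol oxygen on C7a captures the substituted allyl terminus (O1–C2) with water as the only by-product. The closest known reaction types are Pd-catalysed asymmetric allylic dearomatisation of phenols and Pd-catalysed dearomative allylation of acylphloroglucinols, the Pd [3+2] dihydrofuran annulation of cyclic 1,3-diones with but-2-ene-1,4-diyl bis-electrophiles, and the asymmetric allylic etherification that gives 2-isopropenyl-2,3-dihydrobenzofurans; what is new is their union as a desymmetrising cascade with a vinyl epoxide. The dihydrofuran closes in a 5-exo mode on the π-allyl, which leaves the isopropenyl group exocyclic on C2 and is preferred over 7-endo attack at the CH2 terminus. C3a is fixed by the chiral ligand pocket, which has to tell apart the two enantiotopic faces at either prenylated carbon of the mirror-symmetric phenolate (attack on one carbon from above equals attack on the other from below, so a single binary choice remains), while C2 is fixed by ligand-controlled face selection of the second π-allyl, which equilibrates by π–σ–π at its CH2 terminus faster than it cyclises. The step needs C- over O-allylation (O-allyl ethers of so acidic a phenol re-ionise under Pd), distal attack in the C–C event (a carbon that becomes quaternary cannot reach the tertiary terminus), closure through the C7a oxygen instead of the C4 oxygen (the latter is held in the hydrogen-bond chelate with the isobutyryl carbonyl, the former is the free vinylogous-acid OH) and the 2,3a-trans relationship (catalyst control, not yet demonstrated).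

**Step 3**
Reactants: 6 (2S,3aS)-2-isopropenyl dihydrobenzofuranone
Product: 8 CNP0361579.1 [(2S,3aS)-6-hydroxy-2-(2-hydroxypropan-2-yl)-5-isobutyryl-3a,7-diprenyl-2,3-dihydro-1-benzofuran-4(3aH)-one], via tertiary hydroperoxide 7 (not isolated)
Conditions: Mn(dpm)3 (10 mol%), PhSiH3, O2 (1 atm), i-PrOH–CH2Cl2, 0 °C; then PPh3, rt
Reagents that add atoms: dioxygen, O=O
Why: Mukaiyama-type hydrogen-atom-transfer hydration: the metal hydride delivers H• to the CH2 end of the unhindered 1,1-disubstituted alkene faster than to the trisubstituted prenyl alkenes, the tertiary radical is trapped by O2 (Markovnikov) and PPh3 reduces the hydroperoxide, all under neutral conditions that leave the enol ether, the β-triketone and both stereocentres alone; no new stereocentre is formed.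

**Compound list**

1 | phlorisobutyrophenone (2,4,6-trihydroxyisobutyrophenone) | CC(C)C(=O)c1c(O)cc(O)cc1O | starting material
2 | prenyl bromide (1-bromo-3-methylbut-2-ene) | CC(C)=CCBr | starting material
3 | deoxycohumulone (2,4,6-trihydroxy-3,5-diprenylisobutyrophenone) | CC(C)=CCc1c(O)c(CC=C(C)C)c(O)c(C(=O)C(C)C)c1O | intermediate
4 | isoprene monoxide (racemic 2-methyl-2-vinyloxirane) | CC1(C=C)CO1 | starting material
5 | (6S)-3,5-dihydroxy-6-[(2E)-4-hydroxy-3-methylbut-2-en-1-yl]-4,6-bis(3-methylbut-2-en-1-yl)-2-(2-methylpropanoyl)cyclohexa-2,4-dien-1-one | CC(C)=CCC1=C(O)[C@](CC=C(C)C)(C/C=C(\C)CO)C(=O)C(C(=O)C(C)C)=C1O | intermediate (not isolated)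
6 | (2S,3aS)-6-hydroxy-5-isobutyryl-2-(prop-1-en-2-yl)-3a,7-diprenyl-2,3-dihydro-1-benzofuran-4(3aH)-one | CC(C)=CCC1=C2O[C@H](C(C)=C)C[C@]2(CC=C(C)C)C(=O)C(C(=O)C(C)C)=C1O | intermediate
7 | (2S,3aS)-2-(2-hydroperoxypropan-2-yl)-6-hydroxy-5-isobutyryl-3a,7-diprenyl-2,3-dihydro-1-benzofuran-4(3aH)-one | CC(C)=CCC1=C2O[C@H](C(C)(C)OO)C[C@]2(CC=C(C)C)C(=O)C(C(=O)C(C)C)=C1O | intermediate (not isolated)
8 | CNP0361579.1, (2S,3aS)-6-hydroxy-2-(2-hydroxypropan-2-yl)-5-isobutyryl-3a,7-diprenyl-2,3-dihydro-1-benzofuran-4(3aH)-one | CC(C)=CCC1=C2O[C@H](C(C)(C)O)C[C@]2(CC=C(C)C)C(=O)C(C(=O)C(C)C)=C1O | target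

**Step count**

Total: 3 steps. Longest linear sequence: 3 steps (1 → 3 → 6 → 8).

**Steps most likely to fail**

Step 2 (the new method). The risks are:
- insufficient discrimination of the enantiotopic faces at either prenylated carbon in the C–C event;
- mismatched face selection in the ring closure, leading to the 2,3a-cis series;
- competing closure through the chelated oxygen;
- sluggish ionisation of the free allylic alcohol;
- a second allylation of the product;
- erosion of either centre by reversible ionisation of the allylic C–O or C–C bond.

Fallback with known chemistry, setting out from 3 and returning at 8. A third C-prenylation of 3 with 2 in aqueous KOH takes place at a prenyl-bearing ring carbon and gives the dearomatised, achiral colupulone F1. Shi epoxidation (D-fructose-derived ketone, Oxone, carbonate buffer, MeCN–dimethoxymethane–water, 0 °C) of one geminal prenyl group is expected, by the spiro transition-state model, to give the (R)-epoxide F2. Its free enol oxygen opens the oxirane at the secondary carbon in a 5-exo manner with inversion, in the buffer or with a trace of base, and gives 8 directly without passing through 6. C2 is then reagent-controlled, whereas the quaternary centre is not, so a chromatographic separation of diastereomers and of products from epoxidation of the other prenyl group belongs to this route.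

Step 3. The risks are hydrogen-atom transfer to the prenyl alkenes (over-hydration), radical oxidation of the electron-rich enol/enol-ether ring, and sequestration of the metal by the β-triketone. Fallback from 6, returning at 8: ionic Brown oxymercuration–demercuration. Hg(OAc)2 in THF–water at 0 °C attacks the least hindered, 1,1-disubstituted alkene (the selectivity that converts limonene into α-terpineol) and gives the organomercurial F3. NaBH4 in aqueous NaOH then replaces mercury by hydrogen and gives 8; the β-triketone is protected as its enolate under these conditions.

Step 1. The risks are over-alkylation to the dearomatised triprenyl compound, O-prenylation, and incomplete second prenylation, all of which lower the throughput. Fallback from 1, returning at 3: Friedel–Crafts prenylation of the neutral phenol with 2-methylbut-3-en-2-ol and BF3·OEt2 in dioxane at room temperature. The tertiary allyl cation can substitute only the free ring CH positions, so geminal prenylation and O-alkylation are excluded by mechanism. The first product is 3-prenylphlorisobutyrophenone F4, which is resubmitted to the same conditions to give 3.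

**Further compounds**

F1 | step 2 | colupulone [3,5-dihydroxy-4,6,6-tris(3-methylbut-2-en-1-yl)-2-(2-methylpropanoyl)cyclohexa-2,4-dien-1-one] | CC(C)=CCC1=C(O)C(CC=C(C)C)(CC=C(C)C)C(=O)C(C(=O)C(C)C)=C1O
F2 | step 2 | (6S)-6-{[(2R)-3,3-dimethyloxiran-2-yl]methyl}-3,5-dihydroxy-4,6-bis(3-methylbut-2-en-1-yl)-2-(2-methylpropanoyl)cyclohexa-2,4-dien-1-one (formed beside its C6 epimer) | CC(C)=CCC1=C(O)[C@](CC=C(C)C)(C[C@H]2OC2(C)C)C(=O)C(C(=O)C(C)C)=C1O
F3 | step 3 | (2S,3aS)-2-[1-(acetoxymercurio)-2-hydroxypropan-2-yl]-6-hydroxy-5-isobutyryl-3a,7-diprenyl-2,3-dihydro-1-benzofuran-4(3aH)-one (both epimers at the carbinol carbon) | CC(C)=CCC1=C2O[C@H](C(C)(O)C[Hg]OC(C)=O)C[C@]2(CC=C(C)C)C(=O)C(C(=O)C(C)C)=C1O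
F4 | step 1 | 3-prenylphlorisobutyrophenone [2-methyl-1-(2,4,6-trihydroxy-3-prenylphenyl)propan-1-one] | CC(C)=CCc1c(O)cc(O)c(C(=O)C(C)C)c1O
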